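**Retrosynthetic overview**

1. All carbon comes from trans-resveratrol (1). Its ortho-hydroxylation gives piceatannol (3) by way of piceatannol ortho-quinone (2); 2 and 3 are the two halves of cassigarol E (4).
2. Key disconnection of 4: both C–O bonds of the dioxane ring in one retro-[4+2], to the O=C–C=O unit of 2 (heterodiene) and the E-olefin of 3, as in the presumed biogenesis from two piceatannol units.
3. Stereochemistry: trans from suprafacial addition to the E-olefin; (2R,3R) from a chiral phosphoric acid that holds both partners by hydrogen bonds.
4. Ring order: no ring is made before the last step. The 1,4-dioxane ring is the only ring formed, and no protecting group is used.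

Assumption 1: stilbene numbering is used. Ring A is the 3,5-dihydroxyphenyl ring and carries olefin carbon C7; ring B is the catechol ring and carries olefin carbon C8, with hydroxyls at 3′ and 4′ (4′ para to the olefin).

Assumption 2: the phosphoric acid is defined as the enantiomer that gives the (2R,3R) product. The facial sense of a new reaction cannot be guaranteed in advance, but both enantiomers of the acid are equally available.

**Step 1**
Reactants: 1 trans-resveratrol
Product: 3 piceatannol, via piceatannol ortho-quinone 2 (not isolated)
Conditions: IBX (1.05 equiv), DMF, −20 °C → 0 °C, 1 h; then aq Na2S2O4 (2.5 equiv), 0 °C → rt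
Reagents that add atoms: IBX (2-iodoxybenzoic acid), O=C1OI(=O)(O)c2ccccc12
Why: IBX ortho-oxygenation of a phenol: the 4′-phenol, the most easily oxidised of the three because it is conjugated with the stilbene, binds to pentavalent iodine and receives oxygen at its ortho carbon to give ortho-quinone 2, which dithionite reduces in the same flask to the catechol; no stereocentre is formed and the E-olefin is untouched.

**Step 2**
Reactants: 3 piceatannol
Product: 2 piceatannol ortho-quinone
Conditions: NaIO4 (1.05 equiv), EtOAc/H2O, 0 °C, 2 min; cold phase separation, Na2SO4, filtration; kept as an assayed EtOAc solution at −40 °C and used within the hour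
Reagents that add atoms: none
Why: Two-electron dehydrogenation of a catechol by periodate, through a cyclic periodate ester that collapses to the ortho-quinone within seconds, far faster than any attack on ring A or the olefin; it is run in its own flask so that no oxidant, salt or water reaches the enantio-determining step, and no stereocentre is formed.

**Step 3**
Reactants: 2 piceatannol ortho-quinone; 3 piceatannol
Product: 4 cassigarol E
Conditions: TRIP [3,3′-bis(2,4,6-triisopropylphenyl)-1,1′-binaphthyl-2,2′-diyl hydrogen phosphate] (10 mol %, enantiomer giving (2R,3R)-4), 4 Å MS, CH2Cl2/EtOAc 2:1, −40 °C, argon, dark; solution of 2 (1.0 equiv) added over 4 h to 3 (1.3 equiv); silica gel, then crystallisation to upgrade ee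
Reagents that add atoms: none
Why: Proposed new method: an enantioselective inverse-electron-demand oxa-hetero-Diels–Alder reaction in which the acid proton binds the more basic carbonyl oxygen of 2 (the one meta to the styryl group and conjugated with it) while the P=O accepts the 4′-OH of 3, so that the nucleophilic olefin carbon C7 of 3 bonds to the para oxygen of 2 on one enantioface inside the chiral pocket and the phosphate-bound para-quinone methide at C8 is closed at once on the same face by the new phenol oxygen, which gives the natural regiochemistry and carries the E-geometry into the trans-(2R,3R) dioxane; the closest known reactions are the thermal hetero-Diels–Alder additions of ortho-quinones to electron-rich styrenes and the chiral phosphoric acid catalysed cycloadditions of quinone-type electrophiles with hydroxystyrenes.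

**Compound list**

1 | trans-resveratrol, 5-[(E)-2-(4-hydroxyphenyl)ethenyl]benzene-1,3-diol | Oc1ccc(/C=C/c2cc(O)cc(O)c2)cc1 | starting material
2 | piceatannol ortho-quinone, 4-[(E)-2-(3,5-dihydroxyphenyl)ethenyl]cyclohexa-3,5-diene-1,2-dione | O=C1C=CC(/C=C/c2cc(O)cc(O)c2)=CC1=O | intermediate
3 | piceatannol, 4-[(E)-2-(3,5-dihydroxyphenyl)ethenyl]benzene-1,2-diol | Oc1cc(O)cc(/C=C/c2ccc(O)c(O)c2)c1 | intermediate
4 | cassigarol E, 5-[(E)-2-[(2R,3R)-3-(3,4-dihydroxyphenyl)-2-(3,5-dihydroxyphenyl)-2,3-dihydro-1,4-benzodioxin-6-yl]ethenyl]benzene-1,3-diol; trans-dioxane in which the oxygen para to the styryl group is bonded to the carbon bearing the 3,5-dihydroxyphenyl ring | Oc1cc(O)cc(/C=C/c2ccc3c(c2)O[C@H](c2ccc(O)c(O)c2)[C@@H](c2cc(O)cc(O)c2)O3)c1 | target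

**Step count and risks**

Total step count: 3. Longest linear sequence: 3 (1 → 3 → 2 → 4; compound 3 is used in both step 2 and step 3).

Most likely to fail, in order:

Step 3 (enantioselective hetero-Diels–Alder). The risks are low ee from a racemic background or radical pathway, the regioisomeric dioxane, and C–C coupled dimers. The fallback sets out from piceatannol 3 and comes back at cassigarol E 4. Compound 3 is stirred with Ag2CO3 (1.1 equiv) in acetone/toluene at room temperature in the dark. This is a stoichiometric one-electron oxidation that forms the dioxane by phenoxyl-radical O–C7 coupling and closure of the para-quinone methide, with no asymmetric induction. The trans-dioxane is isolated as the racemate, that is 4 together with its mirror image ent-cassigarol E F1. The two are separated by preparative chiral SFC (amylose tris(3,5-dimethylphenylcarbamate) phase, CO2/MeOH). The configuration then comes from a resolution instead of a catalyst.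

Step 1 (IBX hydroxylation). The risk is that the oxidant also attacks the electron-rich positions of ring A, or over-oxidises the product. The fallback sets out from trans-resveratrol 1 and comes back at piceatannol 3. It is a whole-cell biocatalytic hydroxylation with recombinant Escherichia coli expressing the two-component flavin monooxygenase HpaBC, with glycerol, air, pH 7.5 buffer containing Tween 80, at 30 °C. The enzyme hydroxylates only ortho to a para-substituted phenol, so ring A is left alone and no quinone is formed. This fallback makes no new compound (F0).

Step 2 (separate preparation of the quinone). The risk is that 2 takes up water or self-condenses during two-phase handling and storage. The fallback sets out from piceatannol 3 and comes back at cassigarol E 4, so that 2 is never handled. PhI(OAc)2 (0.5 equiv) in CH2Cl2 is added by syringe pump to 3 and TRIP (10 mol %, the enantiomer that delivers 4) at −40 °C. Half of 3 is oxidised in the flask and trapped at once by the other half in a one-flask oxidative dimerisation. The price is acetic acid and iodobenzene in the enantio-determining flask, which is why this is not the main route. This fallback makes no new compound (F0).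

**Further compounds**

F1 | step 3 | ent-cassigarol E, the (2S,3S) enantiomer of 4 | Oc1cc(O)cc(/C=C/c2ccc3c(c2)O[C@@H](c2ccc(O)c(O)c2)[C@H](c2cc(O)cc(O)c2)O3)c1
F0 | step 1 | none | none
F0 | step 2 | none | none
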